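**Retrosynthetic overview**

1. Target 11 ⇒ diacetate 9 by a late C5–H → C5–OH conversion (C–H borylation, then oxidation). The free phenol is made last, so it needs no protecting group and never competes with the two acetylations.
2. 9 ⇒ aryl bromide 6 + (R)-epoxide 4 at the Ar–CH2 bond (key bond): nickel-catalysed electroreductive cross-electrophile coupling with an iodide relay, then acetylation in the same flask.
3. 4 ⇒ (R)-epichlorohydrin 1 + decylmagnesium bromide 2 at C3–C4. The only stereocentre is bought in 1 and never touched afterwards.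
4. 6 ⇒ 2-bromo-6-methoxyphenol 5 by O-acetylation.
5. Rings: the arene is bought intact. The only ring made is the oxirane of 4 (step 1), which is opened again in step 3.

Assumption: decylmagnesium bromide solution and 2-bromo-6-methoxyphenol are bought; reagents that only deliver an acetyl, boron, iodine or oxygen unit are named at their step and not numbered.

**Route**

Step 1
Reactants: 1 (R)-epichlorohydrin; 2 decylmagnesium bromide
Product: 4 (R)-2-undecyloxirane, via bromomagnesium (R)-1-chlorotridecan-2-olate 3 (not isolated)
Conditions: CuI (5 mol %), THF, −40 to −20 °C; then 5 M aq NaOH, MeOH, 0 °C to rt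
Reagents that add atoms: none
Why: Copper-catalysed Grignard opening of the epoxide at its unsubstituted carbon, then intramolecular Williamson closure of the chlorohydrin alkoxide onto the primary chloride; the C2–O bond is never broken, so (R)-1 gives (R)-4 with the same spatial arrangement and the same descriptor.

Step 2
Reactants: 5 2-bromo-6-methoxyphenol
Product: 6 2-bromo-6-methoxyphenyl acetate
Conditions: Ac2O, Et3N, DMAP (5 mol %), CH2Cl2, 0 °C to rt
Reagents that add atoms: acetic anhydride, CC(=O)OC(C)=O
Why: DMAP-catalysed O-acetylation (nucleophilic acyl substitution) installs the aryl acetate of the target and masks the acidic phenol that would otherwise protonate arylnickel species and bind nickel and zinc in step 3.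

Step 3
Reactants: 6 2-bromo-6-methoxyphenyl acetate; 4 (R)-2-undecyloxirane (1.5 equiv)
Product: 9 (R)-1-(2-acetoxy-3-methoxyphenyl)tridecan-2-yl acetate, via (R)-1-iodotridecan-2-ol 7 (not isolated), via (R)-1-(2-acetoxy-3-methoxyphenyl)tridecan-2-ol 8 (not isolated)
Conditions: NiBr2(dme) (10 mol %), 2,2′-bipyridine (10 mol %), NaI (0.5 equiv), Et3N·HCl (1.0 equiv), DMA, undivided cell, Zn anode, reticulated vitreous carbon cathode, constant current (2.3 F/mol), rt; then Ac2O, Et3N, DMAP, rt
Reagents that add atoms: acetic anhydride, CC(=O)OC(C)=O (acetyl of the secondary acetate); sodium iodide, [Na+].[I-] (iodine of intermediate 7 only, released again)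
Why: Proposed new method: nickel-catalysed electroreductive arylation of an unactivated terminal epoxide by an aryl bromide under iodide relay — Et3NH+ I− opens 4 reversibly by SN2 at the CH2 carbon to iodohydrin 7, cathodically generated zerovalent nickel (bipyridine) adds the C–Br bond of 6, a monovalent nickel halide abstracts iodine from 7, the primary β-hydroxyalkyl radical is trapped by the divalent arylnickel, and the resulting trivalent nickel reductively eliminates the Ar–CH2 bond while the zinc anode supplies the electrons; the closest known reactions are the manganese-powder-driven nickel/NaI/Et3N·HCl coupling of terminal epoxides with aryl bromides and the nickel-catalysed electroreductive cross-electrophile coupling of aryl bromides with alkyl bromides at a sacrificial zinc anode; C2–O is never broken, so the (R) centre of 4 is retained, and Ac2O then caps the secondary alcohol (and re-caps the phenol if any acetyl has moved from the ortho OAc to the new hydroxyl).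

Step 4
Reactants: 9 (R)-1-(2-acetoxy-3-methoxyphenyl)tridecan-2-yl acetate
Product: 11 (R)-1-(2-acetoxy-5-hydroxy-3-methoxyphenyl)tridecan-2-yl acetate, via C5 pinacol boronate 10 (not isolated)
Conditions: [Ir(OMe)(cod)]2 (1.5 mol %), 4,4′-di-tert-butyl-2,2′-bipyridine (3 mol %), B2pin2 (1.0 equiv), THF, 80 °C (sealed); then KHSO5 (as Oxone), acetone/H2O, rt, 10 min
Reagents that add atoms: potassium peroxymonosulfate, [K+].[O-]S(=O)(=O)OO (the phenol oxygen); bis(pinacolato)diboron, CC1(C)OB(OC1(C)C)B1OC(C)(C)C(C)(C)O1 (Bpin of intermediate 10 only, lost again)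
Why: Sterically governed iridium-catalysed aromatic C–H borylation (Hartwig–Miyaura type) takes the only ring C–H without an ortho substituent (C5: meta to OMe and to the side chain, para to OAc), and peroxymonosulfate oxidises the boronate in the same flask by 1,2-aryl shift from boron to oxygen (one-pot borylation/oxidation to a phenol); the oxidation is brief and not basic, so both acetates and the stereocentre are untouched.

**Compound list**

1 | (R)-epichlorohydrin, (R)-2-(chloromethyl)oxirane | ClC[C@H]1CO1 | starting material
2 | decylmagnesium bromide | CCCCCCCCCC[Mg]Br | starting material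
3 | bromomagnesium (R)-1-chlorotridecan-2-olate | CCCCCCCCCCC[C@H](CCl)O[Mg]Br | intermediate
4 | (R)-2-undecyloxirane, (R)-1,2-epoxytridecane | CCCCCCCCCCC[C@@H]1CO1 | intermediate
5 | 2-bromo-6-methoxyphenol | COc1cccc(Br)c1O | starting material
6 | 2-bromo-6-methoxyphenyl acetate | COc1cccc(Br)c1OC(C)=O | intermediate
7 | (R)-1-iodotridecan-2-ol | CCCCCCCCCCC[C@H](CI)O | intermediate
8 | (R)-1-(2-acetoxy-3-methoxyphenyl)tridecan-2-ol | CCCCCCCCCCC[C@H](Cc1cccc(OC)c1OC(C)=O)O | intermediate
9 | (R)-1-(2-acetoxy-3-methoxyphenyl)tridecan-2-yl acetate | CCCCCCCCCCC[C@H](Cc1cccc(OC)c1OC(C)=O)OC(C)=O | intermediate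
10 | (R)-1-[2-acetoxy-3-methoxy-5-(4,4,5,5-tetramethyl-1,3,2-dioxaborolan-2-yl)phenyl]tridecan-2-yl acetate | CCCCCCCCCCC[C@H](Cc1cc(B2OC(C)(C)C(C)(C)O2)cc(OC)c1OC(C)=O)OC(C)=O | intermediate
11 | (R)-1-(2-acetoxy-5-hydroxy-3-methoxyphenyl)tridecan-2-yl acetate (CNP0300796.1) | CCCCCCCCCCC[C@H](Cc1cc(O)cc(OC)c1OC(C)=O)OC(C)=O | target

**Step count and risks**

Total step count: 4. Longest linear sequence: 3 steps (1 → 4 → 9 → 11); step 2 is a one-step side branch.

Steps most likely to fail:

Step 3 (the proposed new coupling). Likely failure modes are hydrogen evolution from Et3NH+ at the cathode, zinc-halide-driven diversion of 4 into unreactive halohydrins or rearranged carbonyl compounds, and slow radical capture at the ortho-acetoxy arylnickel leading to hydrodebromination of 6. The fallback uses only known chemistry and replaces the reductive coupling by a polar aryllithium opening of the same epoxide. It sets out from 5 (with 4) and comes back to the route at 9. Phenol 5 is protected with MOMCl/i-Pr2NEt in CH2Cl2 as 1-bromo-3-methoxy-2-(methoxymethoxy)benzene F1. Bromine–lithium exchange with n-BuLi in THF at −78 °C gives [3-methoxy-2-(methoxymethoxy)phenyl]lithium F2, which opens 4 at the CH2 carbon in the presence of BF3·OEt2 at −78 °C to give (R)-1-[3-methoxy-2-(methoxymethoxy)phenyl]tridecan-2-ol F3. HCl in MeOH removes the MOM group to give (R)-1-(2-hydroxy-3-methoxyphenyl)tridecan-2-ol F4, and Ac2O/pyridine/DMAP acetylates both hydroxyls to give 9.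

Step 4 (C–H borylation, then oxidation). Likely failure modes are incomplete or partly OMe-ortho borylation and loss of the aryl acetate or over-oxidation in the oxidation stage. The fallback replaces the C–H borylation by phenol-directed electrophilic bromination and Miyaura borylation. It sets out from 9 and comes back at 10, which is then isolated and oxidised with KHSO5 as in step 4. Pyrrolidine (1.1 equiv, MeCN, 0 °C) cleaves only the aryl acetate of 9 to give (R)-1-(2-hydroxy-3-methoxyphenyl)tridecan-2-yl acetate F5. NBS in MeCN at 0 °C brominates para to the free hydroxyl to give (R)-1-(5-bromo-2-hydroxy-3-methoxyphenyl)tridecan-2-yl acetate F6. Ac2O/Et3N/DMAP gives (R)-1-(2-acetoxy-5-bromo-3-methoxyphenyl)tridecan-2-yl acetate F7, and Pd(dppf)Cl2/KOAc/B2pin2 in dioxane at 85 °C gives 10.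

Step 1 (Grignard opening and ring closure). Likely failure modes are erosion of enantiopurity through halide-induced opening and reclosure of 1 before C–C bond formation, attack at the C–Cl bond, and incomplete closure in the magnesium hydroxide slurry. The fallback replaces the copper/Grignard chemistry by a Yamaguchi-type acetylide opening and isolates the chlorohydrin. It sets out from 1 and comes back at 4. Dec-1-yne and n-BuLi give lithium dec-1-yn-1-ide F8, which opens 1 with BF3·OEt2 in THF at −78 °C to give (R)-1-chlorotridec-4-yn-2-ol F9. Hydrogenation (H2, PtO2, EtOAc) gives (R)-1-chlorotridecan-2-ol F10, and NaOH in aqueous MeOH closes it to 4.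

**Further compounds**

F1 | step 3 | 1-bromo-3-methoxy-2-(methoxymethoxy)benzene | COCOc1c(Br)cccc1OC
F2 | step 3 | [3-methoxy-2-(methoxymethoxy)phenyl]lithium | [Li]c1cccc(OC)c1OCOC
F3 | step 3 | (R)-1-[3-methoxy-2-(methoxymethoxy)phenyl]tridecan-2-ol | CCCCCCCCCCC[C@H](Cc1cccc(OC)c1OCOC)O
F4 | step 3 | (R)-1-(2-hydroxy-3-methoxyphenyl)tridecan-2-ol | CCCCCCCCCCC[C@H](Cc1cccc(OC)c1O)O
F5 | step 4 | (R)-1-(2-hydroxy-3-methoxyphenyl)tridecan-2-yl acetate | CCCCCCCCCCC[C@H](Cc1cccc(OC)c1O)OC(C)=O
F6 | step 4 | (R)-1-(5-bromo-2-hydroxy-3-methoxyphenyl)tridecan-2-yl acetate | CCCCCCCCCCC[C@H](Cc1cc(Br)cc(OC)c1O)OC(C)=O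
F7 | step 4 | (R)-1-(2-acetoxy-5-bromo-3-methoxyphenyl)tridecan-2-yl acetate | CCCCCCCCCCC[C@H](Cc1cc(Br)cc(OC)c1OC(C)=O)OC(C)=O
F8 | step 1 | lithium dec-1-yn-1-ide | [Li]C#CCCCCCCCC
F9 | step 1 | (R)-1-chlorotridec-4-yn-2-ol | CCCCCCCCC#CC[C@H](CCl)O
F10 | step 1 | (R)-1-chlorotridecan-2-ol | CCCCCCCCCCC[C@H](CCl)O
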